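## The problem

The target **30** is a normal-series labdane, (2R,5S,9S,10S,13R)-2-acetoxylabd-8(17)-en-15-oic acid. Labdane numbering is used for all compounds: ring A = C1–C5 and C10, ring B = C5–C10, C17 = methylene carbon on C8, C18/C19 = methyls on C4, C20 = methyl on C10, C11–C15 (C16 on C13) = chain on C9. The skeleton is a trans-decalin whose fusion bond C5–C10 joins a tertiary and a quaternary stereocentre directly beside the gem-dimethyl carbon C4. C5 and C10 must be made together, because nothing else in the molecule can correct them later. Once they stand they control the rest of the ring: the C9 chain is equatorial, so α-face hydrogenation of a C9=C11 alkene and equilibration beside a C8 ketone both give it. A C2 ketone can only take hydride from the α-face, because the β-face is closed by the syn-axial methyls C19 and C20, and that gives the axial 2β-oxygen of the target. C13 is too far from the ring to be controlled by it and has to arrive with the side chain as a single enantiomer. Three groups fix the order of events: the C8=C17 alkene does not survive hydrogenation, hydroboration or strong acid, the hindered acetate does not survive enolate bases or hydroxide, and the C15 acid must be freed last without touching either. The feature that opens the problem is that C2–C3–C4–C5–C6 is the carbon chain of 3,3-dimethylglutaric acid. If O2 and C6 are tied as a δ-lactone and C2 carries the C1=C10 alkene, the ketene acetal C5=C6 and the allylic C2–O bond form a 1,5-diene. A [3,3] shift across it makes C5–C10, contracts the lactone to ring A, and leaves a C1=C2 alkene through which the C2 oxygen can be returned.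

## Retrosynthesis

**C15 ester and C8=C17.** The acid of **30** is released from methyl ester **29** by cutting the O–CH3 bond with iodide, not the acyl–oxygen bond with hydroxide, because only the first leaves the 2β-acetate alone. C8=C17 of **29** is cut back to the ketone of **28**, so the alkene appears only after the last hydrogenation. These cuts remove little complexity, but they decide that C8 is a ketone through the middle of the route, which also keeps C9 adjustable.

**C9–C11.** Cutting this bond separates aldehyde **24** from the bicyclic hydroxy enone **20**. An aldol cut (via **25** and dienone **27**) is preferred to alkylation of a C8 enolate with a C11 halide, because C9 is neopentyl and alkylates poorly, while an aldehyde is a fast electrophile. Dehydration returns C9 to a trigonal state, from which hydrogenation sets it from the α-face. The forward reaction needs enolisation towards C9 only. In **20** this is assured because C7 is an alkene carbon and C2 is already an alcohol.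

**C13.** Aldehyde **24** has one stereocentre, which lies on the mirror plane of 3-methylglutaric acid. The two ester groups of diester **21** are told apart by an esterase (**22**); the free acid arm is reduced (**23**) and oxidised (**24**). Reducing the acid arm of (R)-**22** makes that arm C11–C12 and gives 13R.

**C2–H.** The carbinol of **20** is cut back to the ketone of ene-dione **19**. The cut is placed here because in **19** the other carbonyl group is a conjugated enone and reduces more slowly; after hydrogenation two saturated ketones would have to be told apart. The forward step needs α-face hydride delivery, which the two axial methyls enforce.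

**C6=C7 (ring B).** An aldol-condensation cut leads to keto aldehyde **17**, with C6 as an aldehyde on C5 and C7 as the methyl of a methyl ketone on C9. Cutting here, not at C8–C9 or C9–C10, leaves C5–C10 and both its stereocentres in a monocyclic precursor, and only one six-membered closure is possible. The forward reaction needs the methyl ketone to enolise faster than the hindered C5–H.

**Oxidation levels.** The three carbonyl groups of **17** come from triol **16** in one oxidation. **16** comes from alcohol **14** by hydroboration of C1=C2 (oxygen to C2, away from quaternary C10) and loss of the silyl group, and **14** from acid **13**. No C–C bond is cut, but this shows that **13**, a cyclohex-3-ene-1-carboxylic acid, already holds every core carbon and both fusion stereocentres.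

**C5–C10 (key cut).** In **13** the carboxyl group on C5 and the C1=C2 alkene stand in the relationship of a Claisen product. Cutting C5–C10 and rejoining O–C2 gives the 6-alkenyl δ-lactone **10**. Compared with an intermolecular cycloaddition or an alkylation at C10, this forms the most hindered bond of the target intramolecularly and converts one carbinol centre into two carbon centres. **10** has one controlling stereocentre and a Z-alkene. The forward reaction must pass through the boat that the C3–C4 bridge enforces, and the alkene must be Z so that C20 ends cis to C6.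

**Lactone C–O and C2–H.** **10** is opened to hydroxy ester **9**, and the carbinol is cut back to Z-enone **8**. An enantioselective ketone reduction is preferred to a resolution because the alkenyl and CH2 flanks differ in kind. It must give the 5R alcohol (C2 of the labdane).

**C1–C2.** **8** (via acid **7**) is cut between the carbonyl carbon and the alkene into 3,3-dimethylglutaric anhydride **5** and the Z-alkenyl iodide **4**. The anhydride delivers C2–C6 in one symmetrical, commercial piece. The forward reaction must keep the alkene geometry, which an alkenyllithium does.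

**C10–C20 and C1–I.** **4** comes from iodo alcohol **3**, and **3** from (S)-pent-4-yn-2-ol **1** by adding methyl and iodine across the alkyne. The free homopropargylic hydroxyl is what allows the Z-isomer to be reached by chelation. For this reason the C8 oxygen is carried as a silyl ether, not as a ketal, whose alkyne would have to pass through a cuprate addition to an ynone of uncertain geometry.

## Roads not taken

Alternative 1: Ring B is cut at C9–C10 and C7–C8. Forward, the dienyl butynoate (1R)-4-ethenyl-3,5,5-trimethylcyclohex-3-en-1-yl 4-[(tert-butyldimethylsilyl)oxy]but-2-ynoate A1 would undergo an intramolecular Diels–Alder reaction to the tricyclic dienyl lactone A2.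
- Merits: two ring-B bonds and the C10 quaternary centre form in one step, the tether carbinol directs the face, and C11 and C17 arrive with the dienophile. In ring-B convergence this is better than the chosen plan, which needs four steps from **13** to **19**.
- Weak points: the lactone bridge can only close when O2 and C9 lie on the same face of ring A, so A2 carries the 2α-oxygen, the epimer of the target's, and C2 must still be inverted later. C5 and C9 are left as alkene carbons: C5–H would have to be set by reducing a trisubstituted alkene beside the gem-dimethyl group, and the tetrasubstituted C8=C9 alkene conjugated to the lactone is hard to reduce selectively. C17 arrives oxygenated and C11 at the carboxyl level, so both need redox work before C12–C16 and the C13 centre are attached. The diene terminus C10 is fully substituted, which points to forcing conditions.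
- Comparison: the chosen plan sets C5 together with C10 in one stereospecific event and brings in C9 by a sequence that is also thermodynamically backed.

Alternative 2: The cut is C10–C20. Forward, the (bromomethyl)dimethylsilyl ether methyl 2β-{[(bromomethyl)dimethylsilyl]oxy}-8,8-ethylenedioxy-17,20-dinorlabd-5(10)-en-15-oate A3 would give, with Bu3SnH, an α-silyl radical that adds 6-exo to C10; the C5 radical then takes hydrogen to give the cyclic siloxane A4.
- Merits: the tether needs O2 cis to C20, which is the target's own 2β configuration, so the C2 oxygen is in place, controls C10, and needs no late correction. On this point the road is better than the chosen plan, which gives up the C2 oxygen in the rearrangement and restores it over steps 9, 10 and 12.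
- Weak points: C5 is set by hydrogen-atom transfer to a tertiary radical, and nothing secures the α-face, so a cis-decalin is a real outcome. Addition to a fully substituted alkene carbon must compete with simple reduction of the radical. The C20–Si bond must then be cleaved to C–H. A3 already contains the ring system and the C9 and C13 centres, so the step solves only the last methyl group and leaves the enantioselective construction of the octalin open.
- Comparison: the chosen plan sets the C5/C10 pair stereospecifically through a suprafacial shift.

Alternative 3: The cut is C3–C4 with ring B taken from verbenone. Forward, Lewis-acid activation (TiCl4) of the nopinone silyl enol ether methyl (3R)-3-methyl-5-{4,6,6-trimethyl-2-oxo-4-[2-(trimethylsilyloxy)prop-2-en-1-yl]bicyclo[3.1.1]heptan-3-yl}pentanoate A5 would break the cyclobutane bond C4–C7 and let the enol ether capture the C4 cation, giving methyl 2,8-dioxo-17-norlabdan-15-oate A6.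
- Merits: absolute configuration and the gem-dimethyl group come from the chiral pool, and the C2 oxygen arrives as a ketone without hydroboration. A6 is close to **28** of the chosen route and would be reached in fewer steps; on paper this is the shorter road.
- Weak points: acid-triggered opening of such cyclobutanes normally ends in proton loss from the tertiary cation, and intramolecular capture by a silyl enol ether that must itself survive the Lewis acid is without close precedent. The C10 quaternary centre depends on conjugate addition of a functionalised allyl unit to a hindered enone. In A6 two saturated ketones (C2, C8) must be told apart, whereas in the chosen plan C8 is still an enone when C2 is reduced.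
- Comparison: the chosen plan accepts a longer sequence after the key step in exchange for a key step of a known reaction class and a defined control element for every stereocentre.

Key step: step 7

Assumption: (S)-pent-4-yn-2-ol is used as a single enantiomer only so that **3**–**16** are single diastereomers; its carbinol carbon (C8) is a spectator that becomes a ketone in step 10. Pig liver esterase is taken to cleave the pro-S ester group of **21**, giving the (R)-half-ester.

Step 1
Reactants: 1 (2S)-pent-4-yn-2-ol
Product: 3 (2S,4Z)-5-iodo-4-methylpent-4-en-2-ol, via cyclic Z-alkenylalane chelate 2 (not isolated)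
Conditions: Me3Al, Cp2ZrCl2 (cat.), ClCH2CH2Cl, 0 °C to rt, then 80 °C; I2, THF, −30 to 0 °C; aq. NaHCO3/Na2S2O3
Reagents that add atoms: trimethylaluminium, C[Al](C)C; iodine, II
Why: Zirconium-catalysed syn-carboalumination (Negishi carboalumination) puts methyl on the internal alkyne carbon and aluminium on the terminus; on heating, the alkenylalane isomerises to the alkoxide-chelated Z-isomer 2 (anti-carbometalation of homopropargylic alcohols). Iodinolysis with retention should give the iodide with iodine cis to the CH2 chain.

Step 2
Reactants: 3 (2S,4Z)-5-iodo-4-methylpent-4-en-2-ol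
Product: 4 tert-butyl{[(2S,4Z)-5-iodo-4-methylpent-4-en-2-yl]oxy}dimethylsilane
Conditions: TBSCl, imidazole, DMF, rt
Reagents that add atoms: tert-butyldimethylsilyl chloride, CC(C)(C)[Si](C)(C)Cl
Why: Standard silylation of a secondary alcohol; the silyl ether masks the C8 oxygen through the organolithium, enolate and hydride steps.

Step 3
Reactants: 4 tert-butyl{[(2S,4Z)-5-iodo-4-methylpent-4-en-2-yl]oxy}dimethylsilane; 5 3,3-dimethylglutaric anhydride
Product: 7 (6Z,9S)-9-[(tert-butyldimethylsilyl)oxy]-3,3,7-trimethyl-5-oxodec-6-enoic acid, via alkenyllithium 6 (not isolated)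
Conditions: t-BuLi (2 equiv), Et2O, −78 °C; added to 5 (excess), THF, −78 °C; 1 M HCl
Reagents that add atoms: none
Why: Iodine–lithium exchange proceeds with retention of alkene geometry, and the alkenyllithium opens the symmetrical anhydride once (acylation of an organolithium by a cyclic anhydride), forming C1–C2. Inverse addition at low temperature limits a second addition to the liberated ketone.

Step 4
Reactants: 7 (6Z,9S)-9-[(tert-butyldimethylsilyl)oxy]-3,3,7-trimethyl-5-oxodec-6-enoic acid
Product: 8 methyl (6Z,9S)-9-[(tert-butyldimethylsilyl)oxy]-3,3,7-trimethyl-5-oxodec-6-enoate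
Conditions: Me3SiCHN2, MeOH/toluene, 0 °C
Reagents that add atoms: (trimethylsilyl)diazomethane, C[Si](C)(C)C=[N+]=[N-]
Why: Neutral O-methylation of the acid removes the acidic proton before the borane reduction and avoids base-induced Z/E isomerisation of the β,β-disubstituted enone.

Step 5
Reactants: 8 methyl (6Z,9S)-9-[(tert-butyldimethylsilyl)oxy]-3,3,7-trimethyl-5-oxodec-6-enoate
Product: 9 methyl (5R,6Z,9S)-9-[(tert-butyldimethylsilyl)oxy]-5-hydroxy-3,3,7-trimethyldec-6-enoate
Conditions: (S)-2-methyl-CBS-oxazaborolidine (cat.), catecholborane, toluene, −78 °C; MeOH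
Reagents that add atoms: none
Why: Corey–Bakshi–Shibata reduction of an enone: the alkenyl group acts as the large substituent and the CH2 group as the small one, so the (S)-catalyst should deliver hydride to the face that gives the 5R allylic alcohol (C2 of the labdane). Catecholborane at low temperature favours 1,2-reduction.

Step 6
Reactants: 9 methyl (5R,6Z,9S)-9-[(tert-butyldimethylsilyl)oxy]-5-hydroxy-3,3,7-trimethyldec-6-enoate
Product: 10 (6R)-6-[(1Z,4S)-4-[(tert-butyldimethylsilyl)oxy]-2-methylpent-1-en-1-yl]-4,4-dimethyloxan-2-one
Conditions: PPTS (cat.), toluene, 60 °C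
Reagents that add atoms: none
Why: Acid-catalysed lactonisation of a δ-hydroxy ester, helped by the gem-dimethyl group; the weak acid should not ionise the allylic carbinol, so the stereocentre is kept.

Step 7
Reactants: 10 (6R)-6-[(1Z,4S)-4-[(tert-butyldimethylsilyl)oxy]-2-methylpent-1-en-1-yl]-4,4-dimethyloxan-2-one
Product: 13 (1S,2S)-2-[(2S)-2-[(tert-butyldimethylsilyl)oxy]propyl]-2,6,6-trimethylcyclohex-3-ene-1-carboxylic acid, via silyl ketene acetal 11 (not isolated), via trimethylsilyl ester 12 (not isolated)
Conditions: LiN(i-Pr)2, Me3SiCl/Et3N, THF, −78 °C; toluene, 110 °C; then H2O/THF, citric acid, rt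
Reagents that add atoms: none
Why: Deprotonation at C5, the only α-position, in the presence of Me3SiCl gives the cyclic silyl ketene acetal 11. On heating, the array C5=C6–O–C2–C1=C10 undergoes a suprafacial [3,3]-sigmatropic shift that breaks O–C2 and forms C5–C10, giving silyl ester 12 and, after hydrolysis, acid 13. The closest known reaction type is the Ireland–Claisen rearrangement of alkenyl lactones, a lactone-to-carbocycle ring contraction. Ring A (C5–C10–C1=C2–C3–C4) closes six-membered through the new C5–C10 bond, while the former ring oxygen becomes part of the exocyclic carboxyl group. Because C5 and C2 are tied by the two-atom bridge C3–C4, only a boat transition state is geometrically possible. In that boat the alkene substituent trans to C2 (methyl C20) ends cis to the carboxyl carbon C6 and the cis substituent (C9) ends trans, which is the trans-decalin relationship; the Z-geometry from step 1 secures this. The absolute configuration at C5 and C10 is passed on from the 6R carbinol of step 5, since the new bond forms on the alkene face that carries the C2–O bond. The step needs C5–C10 bond formation to outrun self-condensation of the lactone enolate, which the internal Me3SiCl quench at −78 °C secures.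

Step 8
Reactants: 13 (1S,2S)-2-[(2S)-2-[(tert-butyldimethylsilyl)oxy]propyl]-2,6,6-trimethylcyclohex-3-ene-1-carboxylic acid
Product: 14 [(1S,2S)-2-[(2S)-2-[(tert-butyldimethylsilyl)oxy]propyl]-2,6,6-trimethylcyclohex-3-en-1-yl]methanol
Conditions: LiAlH4, THF, 0 °C to reflux
Reagents that add atoms: none
Why: Hydride reduction of the hindered carboxylic acid to the primary alcohol (C6); the silyl ether and the isolated alkene are inert, and no stereocentre is touched.

Step 9
Reactants: 14 [(1S,2S)-2-[(2S)-2-[(tert-butyldimethylsilyl)oxy]propyl]-2,6,6-trimethylcyclohex-3-en-1-yl]methanol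
Product: 16 (3S,4S)-4-(hydroxymethyl)-3-[(2S)-2-hydroxypropyl]-3,5,5-trimethylcyclohexan-1-ol (C1 epimers), via TBS-protected diol 15 (not isolated)
Conditions: 9-BBN, THF, 65 °C; NaOH, H2O2, 0 °C to rt; then HCl, MeOH, rt
Reagents that add atoms: hydrogen peroxide, OO
Why: Hydroboration with 9-BBN should put boron on C2, the alkene carbon remote from quaternary C10, and alkaline peroxide oxidises the C–B bond with retention; acidic methanol then cleaves the silyl ether. The configuration of the new carbinol does not matter because it is oxidised in step 10.

Step 10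
Reactants: 16 (3S,4S)-4-(hydroxymethyl)-3-[(2S)-2-hydroxypropyl]-3,5,5-trimethylcyclohexan-1-ol (C1 epimers)
Product: 17 (1S,2S)-2,6,6-trimethyl-4-oxo-2-(2-oxopropyl)cyclohexane-1-carbaldehyde
Conditions: Dess–Martin periodinane, NaHCO3, CH2Cl2, rt
Reagents that add atoms: none
Why: Dess–Martin oxidation of all three hydroxyl groups under buffered conditions gives the C6 aldehyde and the C2 and C8 ketones without enolising the aldehyde-bearing C5.

Step 11
Reactants: 17 (1S,2S)-2,6,6-trimethyl-4-oxo-2-(2-oxopropyl)cyclohexane-1-carbaldehyde
Product: 19 4,4,10-trimethyl-trans-octal-6-ene-2,8-dione (labdane numbering; 5α-H and 10β-CH3), via aldol 18 (not isolated)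
Conditions: KOH (cat.), MeOH, 0 °C to rt
Reagents that add atoms: none
Why: Intramolecular aldol condensation: the methyl ketone enolate (C7) adds to the C6 aldehyde and aldol 18 dehydrates to the conjugated enone, closing ring B; every other enolate–carbonyl pairing would give a four-membered ring or a strained bridged aldol that reverts. C5–H lies between two quaternary carbons and should enolise far more slowly than the methyl ketone, so the trans relationship from step 7 becomes the ring fusion.

Step 12
Reactants: 19 4,4,10-trimethyl-trans-octal-6-ene-2,8-dione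
Product: 20 2β-hydroxy-4,4,10-trimethyl-trans-octal-6-en-8-one (labdane numbering; 5α-H and 10β-CH3)
Conditions: NaBH4 (0.3 equiv), EtOH, −10 °C
Reagents that add atoms: none
Why: Borohydride reduces the saturated C2 ketone faster than the conjugated C8 enone. Hydride enters from the α-face because the β-face of C2 is screened by the syn-axial methyls C19 and C20, which should give the axial 2β-alcohol (2R).

Step 13
Reactants: 21 dimethyl 3-methylpentanedioate
Product: 22 (3R)-5-methoxy-3-methyl-5-oxopentanoic acid
Conditions: pig liver esterase, phosphate buffer pH 7/MeOH, −10 °C (pH-stat, NaOH); then HCl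
Reagents that add atoms: water, O
Why: Enzymatic desymmetrisation of a prochiral diester: the esterase hydrolyses one enantiotopic ester group, which sets the future C13 centre.

Step 14
Reactants: 22 (3R)-5-methoxy-3-methyl-5-oxopentanoic acid
Product: 23 methyl (3R)-5-hydroxy-3-methylpentanoate
Conditions: BH3·SMe2, THF, −10 °C to rt; MeOH
Reagents that add atoms: none
Why: Borane reduces the carboxylic acid chemoselectively in the presence of the methyl ester, so the acid arm becomes C11–C12 and the ester arm C14–C15.

Step 15
Reactants: 23 methyl (3R)-5-hydroxy-3-methylpentanoate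
Product: 24 methyl (3R)-3-methyl-5-oxopentanoate
Conditions: Dess–Martin periodinane, NaHCO3, CH2Cl2, 0 °C to rt
Reagents that add atoms: none
Why: Dess–Martin oxidation of the primary alcohol to the aldehyde; the stereocentre is β to the new carbonyl group and cannot epimerise.

Step 16
Reactants: 20 2β-hydroxy-4,4,10-trimethyl-trans-octal-6-en-8-one; 24 methyl (3R)-3-methyl-5-oxopentanoate
Product: 25 methyl (13R)-2β,11-dihydroxy-8-oxo-17-norlabd-6-en-15-oate (C9/C11 epimers)
Conditions: LiN(i-Pr)2 (2.2 equiv), THF, −78 °C; 24; AcOH, −78 °C
Reagents that add atoms: none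
Why: Two equivalents of base give the C2 alkoxide and the kinetic cross-conjugated enolate at C9 (C7 is an alkene carbon and cannot enolise), which adds to the aldehyde (aldol addition), forming C9–C11. The new C9 and C11 configurations do not matter, since both carbons become trigonal in step 17.

Step 17
Reactants: 25 methyl (13R)-2β,11-dihydroxy-8-oxo-17-norlabd-6-en-15-oate (C9/C11 epimers)
Product: 27 methyl (13R)-2β-acetoxy-8-oxo-17-norlabda-6,9(11)-dien-15-oate (E/Z at C9=C11), via diacetate 26 (not isolated)
Conditions: Ac2O, DMAP, pyridine, rt to 40 °C; then DBU, CH2Cl2, 40 °C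
Reagents that add atoms: acetic anhydride, CC(=O)OC(C)=O
Why: DMAP-catalysed acetylation of both hydroxyl groups, then base-induced β-elimination of the C11 acetate (E1cB), gives the exocyclic enone. The acetate left on the hindered axial C2 oxygen is the one the target carries.

Step 18
Reactants: 27 methyl (13R)-2β-acetoxy-8-oxo-17-norlabda-6,9(11)-dien-15-oate (E/Z at C9=C11)
Product: 28 methyl (13R)-2β-acetoxy-8-oxo-17-norlabdan-15-oate (5α-H and 9α-H)
Conditions: H2 (1 atm), 10% Pd/C, EtOAc, rt
Reagents that add atoms: none
Why: Catalytic hydrogenation saturates both conjugated C=C bonds. Hydrogen adds to C9=C11 from the α-face, opposite the axial C10 methyl, placing the chain β and equatorial (9S in the target), which is also the thermodynamic epimer beside the C8 ketone.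

Step 19
Reactants: 28 methyl (13R)-2β-acetoxy-8-oxo-17-norlabdan-15-oate
Product: 29 methyl (13R)-2β-acetoxylabd-8(17)-en-15-oate
Conditions: Zn, CH2Br2, TiCl4, THF/CH2Cl2, 0 °C to rt
Reagents that add atoms: dibromomethane, BrCBr
Why: Takai–Lombardo methylenation: the non-basic zinc–titanium methylene reagent converts hindered, enolisable ketones to methylene compounds without epimerising C9 and leaves the acetate and the methyl ester intact.

Step 20
Reactants: 29 methyl (13R)-2β-acetoxylabd-8(17)-en-15-oate
Product: 30 (2R,5S,9S,10S,13R)-2-acetoxylabd-8(17)-en-15-oic acid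
Conditions: LiI, pyridine, 115 °C; then 1 M HCl
Reagents that add atoms: none
Why: Nucleophilic demethylation: iodide attacks the methyl carbon of the ester (SN2) and releases the carboxylate. The acetate sits on a hindered secondary carbon that cannot be displaced, and the absence of acid and hydroxide spares the exocyclic alkene.

## Compound list

1 | (2S)-pent-4-yn-2-ol | C[C@H](O)CC#C | starting material
2 | (6S)-2,4,6-trimethyl-5,6-dihydro-2H-1,2-oxaluminine (cyclic Z-alkenyl(methyl)aluminium alkoxide chelate) | C[C@H]1CC(C)=C[Al](C)O1 | intermediate
3 | (2S,4Z)-5-iodo-4-methylpent-4-en-2-ol | C[C@H](O)C/C(C)=C\I | intermediate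
4 | tert-butyl{[(2S,4Z)-5-iodo-4-methylpent-4-en-2-yl]oxy}dimethylsilane | C[C@H](O[Si](C)(C)C(C)(C)C)C/C(C)=C\I | intermediate
5 | 3,3-dimethylglutaric anhydride (4,4-dimethyloxane-2,6-dione) | CC1(C)CC(=O)OC(=O)C1 | starting material
6 | [(1Z,4S)-4-[(tert-butyldimethylsilyl)oxy]-2-methylpent-1-en-1-yl]lithium | C[C@H](O[Si](C)(C)C(C)(C)C)C/C(C)=C\[Li] | intermediate
7 | (6Z,9S)-9-[(tert-butyldimethylsilyl)oxy]-3,3,7-trimethyl-5-oxodec-6-enoic acid | OC(=O)CC(C)(C)CC(=O)/C=C(C)\C[C@H](C)O[Si](C)(C)C(C)(C)C | intermediate
8 | methyl (6Z,9S)-9-[(tert-butyldimethylsilyl)oxy]-3,3,7-trimethyl-5-oxodec-6-enoate | COC(=O)CC(C)(C)CC(=O)/C=C(C)\C[C@H](C)O[Si](C)(C)C(C)(C)C | intermediate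
9 | methyl (5R,6Z,9S)-9-[(tert-butyldimethylsilyl)oxy]-5-hydroxy-3,3,7-trimethyldec-6-enoate | COC(=O)CC(C)(C)C[C@@H](O)/C=C(C)\C[C@H](C)O[Si](C)(C)C(C)(C)C | intermediate
10 | (6R)-6-[(1Z,4S)-4-[(tert-butyldimethylsilyl)oxy]-2-methylpent-1-en-1-yl]-4,4-dimethyloxan-2-one | O=C1CC(C)(C)C[C@H](/C=C(C)\C[C@H](C)O[Si](C)(C)C(C)(C)C)O1 | intermediate
11 | (2R)-2-[(1Z,4S)-4-[(tert-butyldimethylsilyl)oxy]-2-methylpent-1-en-1-yl]-4,4-dimethyl-6-[(trimethylsilyl)oxy]-3,4-dihydro-2H-pyran | C[Si](C)(C)OC1=CC(C)(C)C[C@H](/C=C(C)\C[C@H](C)O[Si](C)(C)C(C)(C)C)O1 | intermediate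
12 | trimethylsilyl (1S,2S)-2-[(2S)-2-[(tert-butyldimethylsilyl)oxy]propyl]-2,6,6-trimethylcyclohex-3-ene-1-carboxylate | C[Si](C)(C)OC(=O)[C@H]1C(C)(C)CC=C[C@]1(C)C[C@H](C)O[Si](C)(C)C(C)(C)C | intermediate
13 | (1S,2S)-2-[(2S)-2-[(tert-butyldimethylsilyl)oxy]propyl]-2,6,6-trimethylcyclohex-3-ene-1-carboxylic acid | OC(=O)[C@H]1C(C)(C)CC=C[C@]1(C)C[C@H](C)O[Si](C)(C)C(C)(C)C | intermediate
14 | [(1S,2S)-2-[(2S)-2-[(tert-butyldimethylsilyl)oxy]propyl]-2,6,6-trimethylcyclohex-3-en-1-yl]methanol | OC[C@H]1C(C)(C)CC=C[C@]1(C)C[C@H](C)O[Si](C)(C)C(C)(C)C | intermediate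
15 | (3R,4S)-3-[(2S)-2-[(tert-butyldimethylsilyl)oxy]propyl]-4-(hydroxymethyl)-3,5,5-trimethylcyclohexan-1-ol (C1 epimers) | OC[C@H]1C(C)(C)CC(O)C[C@]1(C)C[C@H](C)O[Si](C)(C)C(C)(C)C | intermediate
16 | (3S,4S)-4-(hydroxymethyl)-3-[(2S)-2-hydroxypropyl]-3,5,5-trimethylcyclohexan-1-ol (C1 epimers) | OC[C@H]1C(C)(C)CC(O)C[C@]1(C)C[C@H](C)O | intermediate
17 | (1S,2S)-2,6,6-trimethyl-4-oxo-2-(2-oxopropyl)cyclohexane-1-carbaldehyde | O=C[C@H]1C(C)(C)CC(=O)C[C@]1(C)CC(C)=O | intermediate
18 | 6-hydroxy-4,4,10-trimethyl-trans-decalin-2,8-dione (labdane numbering; 5α-H, 10β-CH3; C6 epimers) | O=C1CC(O)[C@H]2C(C)(C)CC(=O)C[C@]2(C)C1 | intermediate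
19 | 4,4,10-trimethyl-trans-octal-6-ene-2,8-dione (labdane numbering; 5α-H, 10β-CH3) | O=C1C=C[C@H]2C(C)(C)CC(=O)C[C@]2(C)C1 | intermediate
20 | 2β-hydroxy-4,4,10-trimethyl-trans-octal-6-en-8-one (labdane numbering; 5α-H, 10β-CH3) | O=C1C=C[C@H]2C(C)(C)C[C@@H](O)C[C@]2(C)C1 | intermediate
21 | dimethyl 3-methylpentanedioate (dimethyl 3-methylglutarate) | COC(=O)CC(C)CC(=O)OC | starting material
22 | (3R)-5-methoxy-3-methyl-5-oxopentanoic acid | C[C@@H](CC(=O)OC)CC(=O)O | intermediate
23 | methyl (3R)-5-hydroxy-3-methylpentanoate | C[C@@H](CC(=O)OC)CCO | intermediate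
24 | methyl (3R)-3-methyl-5-oxopentanoate | C[C@@H](CC(=O)OC)CC=O | intermediate
25 | methyl (13R)-2β,11-dihydroxy-8-oxo-17-norlabd-6-en-15-oate (C9/C11 epimers) | O=C1C=C[C@H]2C(C)(C)C[C@@H](O)C[C@]2(C)C1C(O)C[C@@H](C)CC(=O)OC | intermediate
26 | methyl (13R)-2β,11-diacetoxy-8-oxo-17-norlabd-6-en-15-oate (C9/C11 epimers) | O=C1C=C[C@H]2C(C)(C)C[C@@H](OC(C)=O)C[C@]2(C)C1C(OC(C)=O)C[C@@H](C)CC(=O)OC | intermediate
27 | methyl (13R)-2β-acetoxy-8-oxo-17-norlabda-6,9(11)-dien-15-oate (E/Z at C9=C11) | O=C1C=C[C@H]2C(C)(C)C[C@@H](OC(C)=O)C[C@]2(C)C1=CC[C@@H](C)CC(=O)OC | intermediate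
28 | methyl (13R)-2β-acetoxy-8-oxo-17-norlabdan-15-oate (5α-H, 9α-H, 10β-CH3) | O=C1CC[C@H]2C(C)(C)C[C@@H](OC(C)=O)C[C@]2(C)[C@H]1CC[C@@H](C)CC(=O)OC | intermediate
29 | methyl (13R)-2β-acetoxylabd-8(17)-en-15-oate | C=C1CC[C@H]2C(C)(C)C[C@@H](OC(C)=O)C[C@]2(C)[C@H]1CC[C@@H](C)CC(=O)OC | intermediate
30 | (2R,5S,9S,10S,13R)-2-acetoxylabd-8(17)-en-15-oic acid (2β-acetoxy) | C=C1CC[C@H]2C(C)(C)C[C@@H](OC(C)=O)C[C@]2(C)[C@H]1CC[C@@H](C)CC(=O)O | target

## Step count and least certain steps

Total: 20 steps. Longest linear sequence: 17 steps (steps 1–12 and 16–20, from **1**); the side-chain aldehyde **24** takes three steps (13–15) from **21**.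

**Step 7 (key step).** The rearrangement of **11** may be too slow at temperatures the ketene acetal tolerates, because a fully substituted alkene terminus must bond to C5 beside the gem-dimethyl carbon through a boat. On prolonged heating the allylic C2–O bond may ionise, with loss of the stereochemical relay, or the ketene acetal may be lost by stray protonation. The fallback keeps the same [3,3] disconnection but uses the neutral enol ether in place of the ketene acetal. It sets out from **10**: reduction with i-Bu2AlH at −78 °C would give the lactol (6R)-6-[(1Z,4S)-4-[(tert-butyldimethylsilyl)oxy]-2-methylpent-1-en-1-yl]-4,4-dimethyloxan-2-ol F1. Dehydration (MsCl, Et3N, then warming) would give the enol ether (2R)-2-[(1Z,4S)-4-[(tert-butyldimethylsilyl)oxy]-2-methylpent-1-en-1-yl]-4,4-dimethyl-3,4-dihydro-2H-pyran F2. Its thermal Claisen rearrangement (sealed tube, about 200 °C) through the same bridged boat should give the aldehyde (1S,2S)-2-[(2S)-2-[(tert-butyldimethylsilyl)oxy]propyl]-2,6,6-trimethylcyclohex-3-ene-1-carbaldehyde F3 with the same C5/C10 configuration. Reduction with NaBH4 returns to the route at **14**.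

**Step 5.** The two flanks of the ketone, a Z-trisubstituted alkenyl group and a CH2 group that leads to a quaternary carbon, may not be differentiated well enough in the oxazaborolidine complex, giving poor facial selectivity; conjugate reduction is a lesser risk. The fallback forms C1–C2 and the carbinol in one catalytic asymmetric addition and sets out from **4** and **5**. Methanolysis of **5** would give 5-methoxy-3,3-dimethyl-5-oxopentanoic acid F4, borane reduction methyl 5-hydroxy-3,3-dimethylpentanoate F5, and oxidation methyl 3,3-dimethyl-5-oxopentanoate F6. Iodide **4** is converted through **6** and ZnBr2 into bromo[(1Z,4S)-4-[(tert-butyldimethylsilyl)oxy]-2-methylpent-1-en-1-yl]zinc F7. F7 is added to F6 in the presence of Et2Zn and a chiral amino alcohol ligand (3-exo-morpholinoisoborneol, the enantiomer that gives the R carbinol), returning at **9**.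

**Step 3.** The alkenyllithium may add a second time to the ketone set free when the anhydride opens, or may deprotonate the anhydride. The fallback replaces anhydride opening by acylation of an N-methoxy-N-methylamide and sets out from **5** and **6**. MeNH(OMe) opens **5** to 5-[methoxy(methyl)amino]-3,3-dimethyl-5-oxopentanoic acid F8. Its lithium carboxylate is treated with **6**; the chelated tetrahedral intermediate collapses only on work-up, so over-addition is excluded, and the product is **7**.

**Step 1.** The heat-driven E-to-Z isomerisation of the alkenylalane may be incomplete for a secondary alkoxide, leaving a mixture of iodide isomers that is hard to separate. The fallback builds the alkene by conjugate addition and sets out from **1**. Silylation would give tert-butyldimethyl{[(2S)-pent-4-yn-2-yl]oxy}silane F9. Its lithium acetylide opens **5** to (9S)-9-[(tert-butyldimethylsilyl)oxy]-3,3-dimethyl-5-oxodec-6-ynoic acid F10, and Me3SiCHN2 gives methyl (9S)-9-[(tert-butyldimethylsilyl)oxy]-3,3-dimethyl-5-oxodec-6-ynoate F11. syn-Addition of Me2CuLi at −78 °C with low-temperature protonation gives the enone; after removal of any E-isomer the route is rejoined at **8**.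

**Step 16.** The dilithium alkoxide–enolate of **20** may exchange protons with the enolisable aldehyde or the adduct may revert by retro-aldol reaction, giving low conversion. The fallback changes from a lithium enolate to a Lewis-acid-mediated Mukaiyama aldol and sets out from **20**. LiN(i-Pr)2 and Me3SiCl would give 2β,8-bis(trimethylsilyloxy)-4,4,10-trimethyl-trans-octalin-6,8-diene F12. Its TiCl4-mediated addition to **24** at −78 °C, followed by aqueous work-up, returns at **25**.

## Further compounds

F1 | step 7 | (6R)-6-[(1Z,4S)-4-[(tert-butyldimethylsilyl)oxy]-2-methylpent-1-en-1-yl]-4,4-dimethyloxan-2-ol (anomers) | OC1CC(C)(C)C[C@H](/C=C(C)\C[C@H](C)O[Si](C)(C)C(C)(C)C)O1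
F2 | step 7 | (2R)-2-[(1Z,4S)-4-[(tert-butyldimethylsilyl)oxy]-2-methylpent-1-en-1-yl]-4,4-dimethyl-3,4-dihydro-2H-pyran | C1=CC(C)(C)C[C@H](/C=C(C)\C[C@H](C)O[Si](C)(C)C(C)(C)C)O1
F3 | step 7 | (1S,2S)-2-[(2S)-2-[(tert-butyldimethylsilyl)oxy]propyl]-2,6,6-trimethylcyclohex-3-ene-1-carbaldehyde | O=C[C@H]1C(C)(C)CC=C[C@]1(C)C[C@H](C)O[Si](C)(C)C(C)(C)C
F4 | step 5 | 5-methoxy-3,3-dimethyl-5-oxopentanoic acid | COC(=O)CC(C)(C)CC(=O)O
F5 | step 5 | methyl 5-hydroxy-3,3-dimethylpentanoate | COC(=O)CC(C)(C)CCO
F6 | step 5 | methyl 3,3-dimethyl-5-oxopentanoate | COC(=O)CC(C)(C)CC=O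
F7 | step 5 | bromo[(1Z,4S)-4-[(tert-butyldimethylsilyl)oxy]-2-methylpent-1-en-1-yl]zinc | C[C@H](O[Si](C)(C)C(C)(C)C)C/C(C)=C\[Zn]Br
F8 | step 3 | 5-[methoxy(methyl)amino]-3,3-dimethyl-5-oxopentanoic acid | CON(C)C(=O)CC(C)(C)CC(=O)O
F9 | step 1 | tert-butyldimethyl{[(2S)-pent-4-yn-2-yl]oxy}silane | C[C@H](O[Si](C)(C)C(C)(C)C)CC#C
F10 | step 1 | (9S)-9-[(tert-butyldimethylsilyl)oxy]-3,3-dimethyl-5-oxodec-6-ynoic acid | OC(=O)CC(C)(C)CC(=O)C#CC[C@H](C)O[Si](C)(C)C(C)(C)C
F11 | step 1 | methyl (9S)-9-[(tert-butyldimethylsilyl)oxy]-3,3-dimethyl-5-oxodec-6-ynoate | COC(=O)CC(C)(C)CC(=O)C#CC[C@H](C)O[Si](C)(C)C(C)(C)C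
F12 | step 16 | 2β,8-bis(trimethylsilyloxy)-4,4,10-trimethyl-trans-octalin-6,8-diene (labdane numbering; 5α-H, 10β-CH3) | C[Si](C)(C)OC=1C=C[C@H]2C(C)(C)C[C@@H](O[Si](C)(C)C)C[C@]2(C)C=1
A1 | alternative 1 | (1R)-4-ethenyl-3,5,5-trimethylcyclohex-3-en-1-yl 4-[(tert-butyldimethylsilyl)oxy]but-2-ynoate | C=CC1=C(C)C[C@@H](OC(=O)C#CCO[Si](C)(C)C(C)(C)C)CC1(C)C
A2 | alternative 1 | tricyclic dienyl lactone (O2–C11 lactone bridge, C5=C6 and C8=C9 alkenes, C17 silyl ether) | CC(C)(C)[Si](C)(C)OCC1=C2C(=O)O[C@H]3CC(C)(C)C(=CC1)[C@]2(C)C3
A3 | alternative 2 | methyl 2β-{[(bromomethyl)dimethylsilyl]oxy}-8,8-ethylenedioxy-17,20-dinorlabd-5(10)-en-15-oate | C12(OCCO1)CCC3=C(C[C@H](O[Si](C)(C)CBr)CC3(C)C)[C@H]2CC[C@@H](C)CC(=O)OC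
A4 | alternative 2 | cyclic siloxane (O2–SiMe2–C20 bridge) of methyl 8,8-ethylenedioxy-17-norlabdan-15-oate | C12(OCCO1)CC[C@H]3C(C)(C)C[C@@H]4C[C@]3(C[Si](C)(C)O4)[C@H]2CC[C@@H](C)CC(=O)OC
A5 | alternative 3 | methyl (3R)-3-methyl-5-{4,6,6-trimethyl-2-oxo-4-[2-(trimethylsilyloxy)prop-2-en-1-yl]bicyclo[3.1.1]heptan-3-yl}pentanoate | O=C1[C@@H]2C[C@@H](C2(C)C)[C@](C)(CC(=C)O[Si](C)(C)C)[C@H]1CC[C@@H](C)CC(=O)OC
A6 | alternative 3 | methyl 2,8-dioxo-17-norlabdan-15-oate | O=C1CC[C@H]2C(C)(C)CC(=O)C[C@]2(C)[C@H]1CC[C@@H](C)CC(=O)OC
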